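The route rests on reading the central oxazole as a rearranged isoxazole. The feature used is the substitution pattern of the oxazole ring: pyrrol-2-yl on C2, indol-3-yl on C5 and hydrogen on C4. A nitrile oxide–alkyne cycloaddition delivers exactly this pattern on an isoxazole (C3, C5, C4–H). One photochemical operation then cuts N–O and C3–C4 of the isoxazole and makes N3–C4 and O1–C2 of the oxazole. The precursor is the bis-Boc 3-(pyrrol-2-yl)-5-(6-bromo-4-methoxyindol-3-yl)isoxazole. The light-sensitive pyrrole bromine is introduced afterwards, while both nitrogens still carry Boc, and the carbamates are removed last.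

Key step: step 7

Remarks on the chemistry:
- The target is achiral, so no stereocentre has to be set; azirine 13 forms as a racemate and loses its stereocentre in the same step.
- Oxime 9 and chloride 10 are drawn as the E and Z isomers expected to predominate; the geometry disappears in nitrile oxide 11.
- The substituent map was checked and holds: isoxazole C3 becomes oxazole C2 and isoxazole C5 stays C5, so no structure needed correcting.
- Bromination is placed before carbamate removal so that NBS meets an indole that is still deactivated as its carbamate.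

Step 1
Reactants: 1 6-bromo-4-methoxy-1H-indole
Product: 3 tert-butyl 6-bromo-3-iodo-4-methoxyindole-1-carboxylate, via 3-iodoindole 2 (not isolated)
Conditions: I2, KOH, DMF, 0 °C to rt; aqueous Na2S2O3 wash; crude in CH2Cl2, Boc2O, DMAP (cat.), rt
Reagents that add atoms: iodine (II); di-tert-butyl dicarbonate (CC(C)(C)OC(=O)OC(=O)OC(C)(C)C)
Why: Electrophilic aromatic iodination goes to C3, the most nucleophilic indole position, and DMAP-catalysed N-acylation of the crude, light-sensitive 3-iodoindole with Boc2O then gives a stable coupling partner.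

Step 2
Reactants: 3 tert-butyl 6-bromo-3-iodo-4-methoxyindole-1-carboxylate; 4 trimethylsilylacetylene
Product: 5 tert-butyl 6-bromo-4-methoxy-3-[(trimethylsilyl)ethynyl]indole-1-carboxylate
Conditions: PdCl2(PPh3)2 (cat.), CuI (cat.), Et3N, THF, rt
Reagents that add atoms: none
Why: Sonogashira coupling, in which zerovalent palladium inserts into the C3–I bond far faster than into the C6–Br bond at room temperature, so only the iodide should couple and the linear alkyne is indifferent to the peri methoxy group.

Step 3
Reactants: 5 tert-butyl 6-bromo-4-methoxy-3-[(trimethylsilyl)ethynyl]indole-1-carboxylate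
Product: 6 tert-butyl 6-bromo-3-ethynyl-4-methoxyindole-1-carboxylate
Conditions: K2CO3 (0.2 equiv), MeOH/THF, 0 °C
Reagents that add atoms: none
Why: Carbonate-catalysed methanolysis of the alkynyl C–Si bond (protodesilylation) is fast at 0 °C, and with substoichiometric base and a short reaction time the indole carbamate is expected to survive.

Step 4
Reactants: 7 1H-pyrrole-2-carbaldehyde
Product: 8 tert-butyl 2-formylpyrrole-1-carboxylate
Conditions: Boc2O, DMAP (cat.), MeCN, rt
Reagents that add atoms: di-tert-butyl dicarbonate (CC(C)(C)OC(=O)OC(=O)OC(C)(C)C)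
Why: DMAP-catalysed N-acylation of the acidic pyrrole N–H with Boc2O is standard for 2-acylpyrroles and lowers the ring's reactivity towards the chlorinating agent used in step 6.

Step 5
Reactants: 8 tert-butyl 2-formylpyrrole-1-carboxylate
Product: 9 tert-butyl 2-[(E)-(hydroxyimino)methyl]pyrrole-1-carboxylate
Conditions: NH2OH·HCl, NaOAc, EtOH/H2O, 0 °C to rt
Reagents that add atoms: hydroxylamine hydrochloride (Cl.NO)
Why: Acetate-buffered condensation of the aldehyde with hydroxylamine (oxime formation) is much faster than attack on the N-acyl pyrrole carbamate.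

Step 6
Reactants: 9 tert-butyl 2-[(E)-(hydroxyimino)methyl]pyrrole-1-carboxylate; 6 tert-butyl 6-bromo-3-ethynyl-4-methoxyindole-1-carboxylate
Product: 12 tert-butyl 6-bromo-3-[3-(1-Boc-pyrrol-2-yl)isoxazol-5-yl]-4-methoxyindole-1-carboxylate, via hydroximoyl chloride 10 (not isolated), via nitrile oxide 11 (not isolated)
Conditions: 9 (1.5 equiv), NCS (slightly less than 9), DMF, rt; then 6, Et3N (slow addition), 0 °C to rt
Reagents that add atoms: none
Why: Huisgen 1,3-dipolar cycloaddition of a slowly released nitrile oxide to a terminal alkyne, in which steric and frontier-orbital control put the alkyne substituent on C5 and should give only the 3,5-disubstituted isoxazole.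

Step 7
Reactants: 12 tert-butyl 6-bromo-3-[3-(1-Boc-pyrrol-2-yl)isoxazol-5-yl]-4-methoxyindole-1-carboxylate
Product: 15 tert-butyl 6-bromo-3-[2-(1-Boc-pyrrol-2-yl)oxazol-5-yl]-4-methoxyindole-1-carboxylate, via acylazirine 13 (not isolated), via nitrile ylide 14 (not isolated)
Conditions: hν (medium-pressure Hg lamp, 280–370 nm filter), degassed MeCN (5 mM), FEP coil flow reactor, 25 °C
Reagents that add atoms: none
Why: Excitation of the conjugated 5-(indol-3-yl)isoxazole breaks the weak N–O bond and the open vinylnitrene-type diradical recloses between nitrogen and the former C4 to the racemic 2-acyl-2H-azirine 13, a second photon absorbed in the pyrrolyl–C=N band then breaks the azirine C2–C3 bond to nitrile ylide 14, and the acyl oxygen adds to the nitrilium carbon. The closest known reaction type is the photochemical transposition of 3,5-diarylisoxazoles to 2,5-diaryloxazoles through 2-acylazirines, which is established in batch and in continuous flow. The oxazole ring closes by a 6π 1,5-dipolar electrocyclisation of the acyl nitrile ylide (formally 5-endo-dig, oxygen onto the nitrilium carbon), which makes O1–C2 after N3–C4 was made in the transient three-membered ring (3-exo-trig closure of the nitrene nitrogen). No stereocentre is created in the product, because the one stereocentre of azirine 13 is lost on ring opening. The step needs N–O cleavage to outrun homolysis of the indole C6–Br bond and photo-Fries chemistry of the carbamates: the N–O bond is by far the weakest bond, the extended chromophore absorbs above 280 nm so the filter can exclude shorter-wave light, the pyrrole carries no bromine yet, and the short, uniform exposure in the flow coil takes the oxazole out of the light before secondary photolysis. Azirine excited in its acyl n,π* band returns to isoxazole 12 and re-enters the cycle while oxazole formation is irreversible, and with both N–H groups masked and dry, degassed acetonitrile as solvent the nitrile ylide meets no proton source, nucleophile or oxygen.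

Step 8
Reactants: 15 tert-butyl 6-bromo-3-[2-(1-Boc-pyrrol-2-yl)oxazol-5-yl]-4-methoxyindole-1-carboxylate
Product: 16 tert-butyl 6-bromo-3-[2-(5-bromo-1-Boc-pyrrol-2-yl)oxazol-5-yl]-4-methoxyindole-1-carboxylate
Conditions: NBS (1.0 equiv), THF, −78 °C to 0 °C, dark
Reagents that add atoms: N-bromosuccinimide (O=C1CCC(=O)N1Br)
Why: Electrophilic aromatic bromination should take the free α-position C5 of the N-Boc pyrrole, the most electron-rich site left, because the indole is deactivated as its carbamate with C3 blocked and the oxazole C4–H is inert to NBS at low temperature.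

Step 9
Reactants: 16 tert-butyl 6-bromo-3-[2-(5-bromo-1-Boc-pyrrol-2-yl)oxazol-5-yl]-4-methoxyindole-1-carboxylate
Product: 17 5-(6-bromo-4-methoxy-1H-indol-3-yl)-2-(5-bromo-1H-pyrrol-2-yl)oxazole
Conditions: K2CO3, MeOH/THF, rt to 40 °C
Reagents that add atoms: none
Why: Base-mediated methanolysis of both azole carbamates (N-acyl pyrrole and N-acyl indole react as activated amides) should free the two N–H groups without acid, which could cause protodebromination or bromine migration on the bromopyrrole.

Compound list
1 | 6-bromo-4-methoxy-1H-indole | COc1cc(Br)cc2[nH]ccc12 | starting material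
2 | 6-bromo-3-iodo-4-methoxy-1H-indole (carried on crude) | COc1cc(Br)cc2[nH]cc(I)c12 | intermediate
3 | tert-butyl 6-bromo-3-iodo-4-methoxyindole-1-carboxylate | COc1cc(Br)cc2n(C(=O)OC(C)(C)C)cc(I)c12 | intermediate
4 | trimethylsilylacetylene | C#C[Si](C)(C)C | starting material
5 | tert-butyl 6-bromo-4-methoxy-3-[(trimethylsilyl)ethynyl]indole-1-carboxylate | COc1cc(Br)cc2n(C(=O)OC(C)(C)C)cc(C#C[Si](C)(C)C)c12 | intermediate
6 | tert-butyl 6-bromo-3-ethynyl-4-methoxyindole-1-carboxylate | COc1cc(Br)cc2n(C(=O)OC(C)(C)C)cc(C#C)c12 | intermediate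
7 | 1H-pyrrole-2-carbaldehyde | O=Cc1ccc[nH]1 | starting material
8 | tert-butyl 2-formylpyrrole-1-carboxylate | O=Cc1cccn1C(=O)OC(C)(C)C | intermediate
9 | tert-butyl 2-[(E)-(hydroxyimino)methyl]pyrrole-1-carboxylate | O/N=C/c1cccn1C(=O)OC(C)(C)C | intermediate
10 | tert-butyl 2-[(Z)-chloro(hydroxyimino)methyl]pyrrole-1-carboxylate (formed in the flask) | O/N=C(\Cl)c1cccn1C(=O)OC(C)(C)C | intermediate
11 | 1-(tert-butoxycarbonyl)pyrrole-2-carbonitrile oxide (formed in the flask) | [O-][N+]#Cc1cccn1C(=O)OC(C)(C)C | intermediate
12 | tert-butyl 6-bromo-3-[3-(1-Boc-pyrrol-2-yl)isoxazol-5-yl]-4-methoxyindole-1-carboxylate | COc1cc(Br)cc2n(C(=O)OC(C)(C)C)cc(-c3cc(-c4cccn4C(=O)OC(C)(C)C)no3)c12 | intermediate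
13 | tert-butyl 6-bromo-3-{[3-(1-Boc-pyrrol-2-yl)-2H-azirin-2-yl]carbonyl}-4-methoxyindole-1-carboxylate (racemic, transient) | COc1cc(Br)cc2n(C(=O)OC(C)(C)C)cc(C(=O)C3N=C3c4cccn4C(=O)OC(C)(C)C)c12 | intermediate
14 | nitrile ylide from C2–C3 opening of 13: (1-Boc-pyrrol-2-yl)C≡N(+)–CH(−)–C(=O)(1-Boc-6-bromo-4-methoxyindol-3-yl) (transient) | COc1cc(Br)cc2n(C(=O)OC(C)(C)C)cc(C(=O)[CH-][N+]#Cc3cccn3C(=O)OC(C)(C)C)c12 | intermediate
15 | tert-butyl 6-bromo-3-[2-(1-Boc-pyrrol-2-yl)oxazol-5-yl]-4-methoxyindole-1-carboxylate | COc1cc(Br)cc2n(C(=O)OC(C)(C)C)cc(-c3cnc(-c4cccn4C(=O)OC(C)(C)C)o3)c12 | intermediate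
16 | tert-butyl 6-bromo-3-[2-(5-bromo-1-Boc-pyrrol-2-yl)oxazol-5-yl]-4-methoxyindole-1-carboxylate | COc1cc(Br)cc2n(C(=O)OC(C)(C)C)cc(-c3cnc(-c4ccc(Br)n4C(=O)OC(C)(C)C)o3)c12 | intermediate
17 | 5-(6-bromo-4-methoxy-1H-indol-3-yl)-2-(5-bromo-1H-pyrrol-2-yl)oxazole | COc1cc(Br)cc2[nH]cc(-c3cnc(-c4ccc(Br)[nH]4)o3)c12 | target

Total step count: 9 (steps 4 and 5 form the pyrrole branch, which joins at step 6).
Longest linear sequence: 7 steps (1, 2, 3, 6, 7, 8, 9 from compound 1).

Steps most likely to fail

1. Step 7. Carbon–bromine homolysis or carbamate photochemistry may compete with N–O cleavage, or the azirine may cycle back to the isoxazole or drift to ketenimine-type products instead of opening to the nitrile ylide. The fallback builds the oxazole by cross-coupling instead of ring transposition; it sets out from iodide 3 and returns at oxazole 15. Suzuki–Miyaura coupling of 3 with commercial 2-(triisopropylsilyl)oxazol-5-ylboronic acid pinacol ester (Pd(dppf)Cl2, K3PO4, dioxane/H2O, 60 °C, C–I before C–Br) should give tert-butyl 6-bromo-4-methoxy-3-[2-(triisopropylsilyl)oxazol-5-yl]indole-1-carboxylate F1. TBAF in THF should remove the silyl group to give tert-butyl 6-bromo-4-methoxy-3-(oxazol-5-yl)indole-1-carboxylate F2. Deprotonation at oxazole C2 with LiHMDS in THF at −78 °C and an I2 quench should give tert-butyl 6-bromo-3-(2-iodooxazol-5-yl)-4-methoxyindole-1-carboxylate F3. A second Suzuki–Miyaura coupling with commercial 1-Boc-pyrrole-2-boronic acid (Pd(PPh3)4, K2CO3, DME/H2O, 60 °C) should then deliver 15.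

2. Step 8. Site selectivity may be lost (attack at pyrrole C4 or on the methoxy-activated benzo ring of the indole), over-bromination may occur, or the doubly deactivated pyrrole may react too slowly. The fallback reverses the order of the end game; it sets out from 15 and returns at target 17. Methanolysis of both carbamates (K2CO3, MeOH/THF) should give 5-(6-bromo-4-methoxy-1H-indol-3-yl)-2-(1H-pyrrol-2-yl)oxazole F4. Its free pyrrole α-position is far more nucleophilic and should take one equivalent of NBS in THF at −78 °C to give 17 directly.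

3. Step 6. The nitrile oxide may dimerise to the furoxan faster than it adds to the peri-hindered indolyl alkyne, and the pyrrole ring may be chlorinated while the hydroximoyl chloride forms. The fallback makes the indole–isoxazole bond by cross-coupling; it sets out from oxime 9 and iodide 3 and returns at isoxazole 12, so steps 2 and 3 are not needed. Nitrile oxide 11, generated as before, is intercepted by a large excess of commercial ethynyltributylstannane, an unhindered dipolarophile, to give tert-butyl 2-[5-(tributylstannyl)isoxazol-3-yl]pyrrole-1-carboxylate F5. Stille coupling of F5 with 3 (Pd(PPh3)4, CuI, DMF, 60 °C, C–I selective) should then give 12.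

Further compounds
F1 | step 7 | tert-butyl 6-bromo-4-methoxy-3-[2-(triisopropylsilyl)oxazol-5-yl]indole-1-carboxylate | COc1cc(Br)cc2n(C(=O)OC(C)(C)C)cc(-c3cnc([Si](C(C)C)(C(C)C)C(C)C)o3)c12
F2 | step 7 | tert-butyl 6-bromo-4-methoxy-3-(oxazol-5-yl)indole-1-carboxylate | COc1cc(Br)cc2n(C(=O)OC(C)(C)C)cc(-c3cnco3)c12
F3 | step 7 | tert-butyl 6-bromo-3-(2-iodooxazol-5-yl)-4-methoxyindole-1-carboxylate | COc1cc(Br)cc2n(C(=O)OC(C)(C)C)cc(-c3cnc(I)o3)c12
F4 | step 8 | 5-(6-bromo-4-methoxy-1H-indol-3-yl)-2-(1H-pyrrol-2-yl)oxazole | COc1cc(Br)cc2[nH]cc(-c3cnc(-c4ccc[nH]4)o3)c12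
F5 | step 6 | tert-butyl 2-[5-(tributylstannyl)isoxazol-3-yl]pyrrole-1-carboxylate | CCCC[Sn](CCCC)(CCCC)c1cc(-c2cccn2C(=O)OC(C)(C)C)no1
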